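**Retrosynthetic overview**
- The two hydroxyls are unmasked last from a di(propan-2-yl)silylene bridge that locks the 3Z trisubstituted alkene inside an eight-membered 1,3-dioxa-2-silacyclooctene.
- Key disconnection: that silacycle and the butenolide are both opened retro-metathetically to one acyclic silaketal; forward, a single double ring-closing metathesis forms both rings (silacycle first, butenolide second).
- The silaketal splits at silicon into a C19 allylic alcohol (fragment A) and a C10 (R)-homoallylic alcohol acrylate (fragment B).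
- Fragment A: dihydro-β-ionone supplies the trimethylcyclohexene ring ready-made (a cationic polyene closure would not stop at one ring); alkyne formation, Zr-catalysed carboalumination (7E alkene), oxirane opening, bromide, carbomagnesiation of propargyl alcohol.
- Fragment B: 2-methylidenepropane-1,3-diol, mono-acrylate, enal, Brown allylation (sets the only stereocentre, R).

Assumption: the target is taken as drawn, i.e. (R) at the carbinol carbon, 3Z (CH2OH cis to the carbinol-bearing chain) and 7E; dihydro-β-ionone, 2-methylidenepropane-1,3-diol and (+)-Ipc2BOMe are catalogue chemicals.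

**Route**

Step 1
Reactants: 1 4-(2,6,6-trimethylcyclohex-1-en-1-yl)butan-2-one (dihydro-β-ionone)
Product: 3 2-(but-3-yn-1-yl)-1,3,3-trimethylcyclohex-1-ene, via enol phosphate 2 (not isolated)
Conditions: LDA (1.05 equiv), THF, −78 °C; ClP(O)(OEt)2, −78 °C → rt; then LDA (2.3 equiv), THF, −78 °C → rt; aq. NH4Cl
Reagents that add atoms: none
Why: Kinetic deprotonation takes the methyl side of the ketone, the enolate is O-phosphorylated and excess LDA eliminates diethyl phosphate from the terminal enol phosphate (Negishi methyl ketone to terminal alkyne conversion); no stereocentre is involved.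

Step 2
Reactants: 3 2-(but-3-yn-1-yl)-1,3,3-trimethylcyclohex-1-ene
Product: 6 (3E)-4-methyl-6-(2,6,6-trimethylcyclohex-1-en-1-yl)hex-3-en-1-ol, via alkenylalane 4 (not isolated), via lithium alanate 5 (not isolated)
Conditions: Me3Al (2 equiv), Cp2ZrCl2 (0.25 equiv), (CH2Cl)2, rt, 12 h; evaporate volatiles, hexane; n-BuLi (1 equiv), 0 °C; oxirane (3 equiv), THF, 0 °C → rt; 1 M HCl, 0 °C
Reagents that add atoms: trimethylaluminium, C[Al](C)C; oxirane, C1CO1
Why: Zr-catalysed Negishi carboalumination adds Me and Al syn across the alkyne with Me on the internal carbon (>98% E), and the lithium alanate opens oxirane with retention of alkene geometry, which fixes the 7E alkene of the target.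

Step 3
Reactants: 6 (3E)-4-methyl-6-(2,6,6-trimethylcyclohex-1-en-1-yl)hex-3-en-1-ol
Product: 7 2-[(3E)-6-bromo-3-methylhex-3-en-1-yl]-1,3,3-trimethylcyclohex-1-ene
Conditions: CBr4, PPh3, CH2Cl2, 0 °C
Reagents that add atoms: tetrabromomethane, BrC(Br)(Br)Br
Why: Appel reaction, an SN2 displacement of the primary oxyphosphonium by bromide under neutral conditions that leaves both alkenes untouched.

Step 4
Reactants: 7 2-[(3E)-6-bromo-3-methylhex-3-en-1-yl]-1,3,3-trimethylcyclohex-1-ene
Product: 10 (5E)-6-methyl-2-methylidene-8-(2,6,6-trimethylcyclohex-1-en-1-yl)oct-5-en-1-ol (fragment A), via Grignard reagent 8 (not isolated), via alkenylmagnesium adduct 9 (not isolated)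
Conditions: Mg, THF, rt; separately prop-2-yn-1-ol (1.5 equiv), i-PrMgCl (1.45 equiv), THF, 0 °C; combine, CuI (10 mol %), THF/Et2O, 0 °C → rt, 16 h; aq. NH4Cl
Reagents that add atoms: prop-2-yn-1-ol, C#CCO
Why: CuI-catalysed, alkoxide-directed anti-carbomagnesiation of propargyl alcohol (Duboudin-type) puts the alkyl group on the internal alkyne carbon, and protonolysis of the alkenyl–Mg bond gives the 2-substituted allyl alcohol; keeping the Grignard at or below rt avoids E/Z scrambling of the remote alkene.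

Step 5
Reactants: 11 2-methylidenepropane-1,3-diol
Product: 12 2-(hydroxymethyl)prop-2-en-1-yl prop-2-enoate
Conditions: 11 (3 equiv), acryloyl chloride (1 equiv), Et3N, CH2Cl2, −40 → 0 °C
Reagents that add atoms: acryloyl chloride, C=CC(=O)Cl
Why: Statistical mono-acylation of a symmetrical diol used in three-fold excess (esterification by an acid chloride) gives mainly the mono-acrylate, and the water-soluble diol is washed out.

Step 6
Reactants: 12 2-(hydroxymethyl)prop-2-en-1-yl prop-2-enoate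
Product: 13 2-formylprop-2-en-1-yl prop-2-enoate
Conditions: activated MnO2 (15 equiv), CH2Cl2, rt; filter, BHT (trace), use crude at once
Reagents that add atoms: none
Why: MnO2 oxidises the allylic primary alcohol to the 2-substituted acrolein under neutral heterogeneous conditions that neither hydrolyse nor polymerise the acrylate.

Step 7
Reactants: 13 2-formylprop-2-en-1-yl prop-2-enoate
Product: 15 (3R)-3-hydroxy-2-methylidenehex-5-en-1-yl prop-2-enoate (fragment B), via borinate ester 14 (not isolated)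
Conditions: (+)-Ipc2BOMe, allylMgBr, Et2O, 0 °C → rt, filter off Mg salts under Ar; 13, Et2O, −100 → −78 °C; pH 7 buffer, MeOH, 30% H2O2, 0 °C
Reagents that add atoms: allylmagnesium bromide, C=CC[Mg]Br
Why: Brown allylboration, in which (+)-Ipc2B(allyl) adds through a chair Zimmerman–Traxler transition state to the Re face of the aldehyde and sets the (R) carbinol centre (about 90–95% ee expected for an α-branched enal) without touching the acrylate; neutral H2O2 then cleaves the B–O and B–C bonds.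

Step 8
Reactants: 15 (3R)-3-hydroxy-2-methylidenehex-5-en-1-yl prop-2-enoate; 10 (5E)-6-methyl-2-methylidene-8-(2,6,6-trimethylcyclohex-1-en-1-yl)oct-5-en-1-ol
Product: 17 {[(3R)-2-methylidene-1-(prop-2-enoyloxy)hex-5-en-3-yl]oxy}{[(5E)-6-methyl-2-methylidene-8-(2,6,6-trimethylcyclohex-1-en-1-yl)oct-5-en-1-yl]oxy}di(propan-2-yl)silane, via chlorosilane 16 (not isolated)
Conditions: iPr2SiCl2 (1.05 equiv), imidazole, CH2Cl2, 0 °C, 1 h; then 10 (0.95 equiv), imidazole, 0 °C → rt
Reagents that add atoms: dichlorodi(propan-2-yl)silane, CC(C)[Si](Cl)(Cl)C(C)C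
Why: Sequential silylation, in which the hindered secondary alcohol reacts only once with iPr2SiCl2 and the resulting monochlorosilane is then captured by the unhindered primary allylic alcohol to give the unsymmetrical silaketal (temporary silicon tether); the stereocentre is untouched.

Step 9
Reactants: 17 {[(3R)-2-methylidene-1-(prop-2-enoyloxy)hex-5-en-3-yl]oxy}{[(5E)-6-methyl-2-methylidene-8-(2,6,6-trimethylcyclohex-1-en-1-yl)oct-5-en-1-yl]oxy}di(propan-2-yl)silane
Product: 19 4-[(5Z,8R)-5-[(3E)-4-methyl-6-(2,6,6-trimethylcyclohex-1-en-1-yl)hex-3-en-1-yl]-2,2-di(propan-2-yl)-1,3-dioxa-2-silacyclooct-5-en-8-yl]furan-2(5H)-one, via eight-membered silaketal acrylate 18 (not isolated)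
Conditions: second-generation Hoveyda–Grubbs catalyst [RuCl2(H2IMes)(=CH-2-(i-PrO)C6H4)] (3 × 5 mol %), 2,6-dichloro-1,4-benzoquinone (20 mol %), toluene (1–2 mM), 80 → 110 °C, Ar sparge
Reagents that add atoms: none
Why: Proposed new method: a tandem double ring-closing metathesis in which the Ru carbene loads on the only monosubstituted alkene (the allyl group) and closes onto the tethered 1,1-disubstituted alkene to give the eight-membered silaketal, whose ring enforces the Z trisubstituted alkene (CH2O cis to the carbinol chain), after which the acrylate/1,1-disubstituted pair closes irreversibly to the butenolide while the trisubstituted 7E and tetrasubstituted ring alkenes are too hindered to react; the closest known reactions are temporary silicon-tethered RCM to Z-trisubstituted alkenes and RCM of 2-substituted allyl acrylates to 4-substituted butenolides.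

Step 10
Reactants: 19 4-[(5Z,8R)-5-[(3E)-4-methyl-6-(2,6,6-trimethylcyclohex-1-en-1-yl)hex-3-en-1-yl]-2,2-di(propan-2-yl)-1,3-dioxa-2-silacyclooct-5-en-8-yl]furan-2(5H)-one
Product: 20 4-[(1R,3Z,7E)-1-hydroxy-4-(hydroxymethyl)-8-methyl-10-(2,6,6-trimethylcyclohex-1-en-1-yl)deca-3,7-dien-1-yl]furan-2(5H)-one (CNP0151336.2)
Conditions: HF·pyridine, pyridine, THF, 0 °C → rt
Reagents that add atoms: none
Why: Fluoride-mediated Si–O cleavage under buffered, non-basic conditions releases both hydroxyls, so the base-sensitive butenolide, the γ-acidic carbinol centre and both alkene geometries are unchanged.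

**Compound list**
1 | 4-(2,6,6-trimethylcyclohex-1-en-1-yl)butan-2-one (dihydro-β-ionone) | CC(=O)CCC1=C(C)CCCC1(C)C | starting material
2 | diethyl 4-(2,6,6-trimethylcyclohex-1-en-1-yl)but-1-en-2-yl phosphate | C=C(CCC1=C(C)CCCC1(C)C)OP(=O)(OCC)OCC | intermediate
3 | 2-(but-3-yn-1-yl)-1,3,3-trimethylcyclohex-1-ene | C#CCCC1=C(C)CCCC1(C)C | intermediate
4 | dimethyl[(1E)-2-methyl-4-(2,6,6-trimethylcyclohex-1-en-1-yl)but-1-en-1-yl]alumane (Al cis to the methyl) | C[Al](C)/C=C(\C)CCC1=C(C)CCCC1(C)C | intermediate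
5 | lithium butyl(dimethyl)[(1E)-2-methyl-4-(2,6,6-trimethylcyclohex-1-en-1-yl)but-1-en-1-yl]alanate | [Li+].CCCC[Al-](C)(C)/C=C(\C)CCC1=C(C)CCCC1(C)C | intermediate
6 | (3E)-4-methyl-6-(2,6,6-trimethylcyclohex-1-en-1-yl)hex-3-en-1-ol | OCC/C=C(\C)CCC1=C(C)CCCC1(C)C | intermediate
7 | 2-[(3E)-6-bromo-3-methylhex-3-en-1-yl]-1,3,3-trimethylcyclohex-1-ene | BrCC/C=C(\C)CCC1=C(C)CCCC1(C)C | intermediate
8 | bromo[(3E)-4-methyl-6-(2,6,6-trimethylcyclohex-1-en-1-yl)hex-3-en-1-yl]magnesium | Br[Mg]CC/C=C(\C)CCC1=C(C)CCCC1(C)C | intermediate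
9 | chloromagnesium (2Z)-3-(bromomagnesio)-2-[(3E)-4-methyl-6-(2,6,6-trimethylcyclohex-1-en-1-yl)hex-3-en-1-yl]prop-2-en-1-olate (Mg cis to CH2O) | Cl[Mg]OC/C(=C\[Mg]Br)CC/C=C(\C)CCC1=C(C)CCCC1(C)C | intermediate
10 | (5E)-6-methyl-2-methylidene-8-(2,6,6-trimethylcyclohex-1-en-1-yl)oct-5-en-1-ol (fragment A) | OCC(=C)CC/C=C(\C)CCC1=C(C)CCCC1(C)C | intermediate
11 | 2-methylidenepropane-1,3-diol | OCC(=C)CO | starting material
12 | 2-(hydroxymethyl)prop-2-en-1-yl prop-2-enoate | C=CC(=O)OCC(=C)CO | intermediate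
13 | 2-formylprop-2-en-1-yl prop-2-enoate | C=CC(=O)OCC(=C)C=O | intermediate
14 | (3R)-2-methylidene-1-(prop-2-enoyloxy)hex-5-en-3-yl diisopinocampheylborinate (Ipc groups from (−)-α-pinene) | C=CC(=O)OCC(=C)[C@@H](CC=C)OB([C@H]1C[C@H]2C[C@@H]([C@@H]1C)C2(C)C)[C@H]1C[C@H]2C[C@@H]([C@@H]1C)C2(C)C | intermediate
15 | (3R)-3-hydroxy-2-methylidenehex-5-en-1-yl prop-2-enoate (fragment B) | C=CC(=O)OCC(=C)[C@H](O)CC=C | intermediate
16 | (3R)-3-{[chlorodi(propan-2-yl)silyl]oxy}-2-methylidenehex-5-en-1-yl prop-2-enoate | C=CC(=O)OCC(=C)[C@@H](CC=C)O[Si](Cl)(C(C)C)C(C)C | intermediate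
17 | {[(3R)-2-methylidene-1-(prop-2-enoyloxy)hex-5-en-3-yl]oxy}{[(5E)-6-methyl-2-methylidene-8-(2,6,6-trimethylcyclohex-1-en-1-yl)oct-5-en-1-yl]oxy}di(propan-2-yl)silane | C=CC(=O)OCC(=C)[C@@H](CC=C)O[Si](C(C)C)(C(C)C)OCC(=C)CC/C=C(\C)CCC1=C(C)CCCC1(C)C | intermediate
18 | 2-[(5Z,8R)-5-[(3E)-4-methyl-6-(2,6,6-trimethylcyclohex-1-en-1-yl)hex-3-en-1-yl]-2,2-di(propan-2-yl)-1,3-dioxa-2-silacyclooct-5-en-8-yl]prop-2-en-1-yl prop-2-enoate | C=CC(=O)OCC(=C)[C@H]1C/C=C(/CC/C=C(\C)CCC2=C(C)CCCC2(C)C)CO[Si](C(C)C)(C(C)C)O1 | intermediate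
19 | 4-[(5Z,8R)-5-[(3E)-4-methyl-6-(2,6,6-trimethylcyclohex-1-en-1-yl)hex-3-en-1-yl]-2,2-di(propan-2-yl)-1,3-dioxa-2-silacyclooct-5-en-8-yl]furan-2(5H)-one | O=C1OCC(=C1)[C@H]2C/C=C(/CC/C=C(\C)CCC3=C(C)CCCC3(C)C)CO[Si](C(C)C)(C(C)C)O2 | intermediate
20 | 4-[(1R,3Z,7E)-1-hydroxy-4-(hydroxymethyl)-8-methyl-10-(2,6,6-trimethylcyclohex-1-en-1-yl)deca-3,7-dien-1-yl]furan-2(5H)-one | CC1=C(CC/C(C)=C/CC/C(=C/C[C@@H](O)C2=CC(=O)OC2)CO)C(C)(C)CCC1 | target

**Count**
Total steps: 10. Longest linear sequence: 7 (steps 1, 2, 3, 4, 8, 9, 10); fragment B is a 3-step branch (steps 5–7).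

**Three steps most likely to fail, with fallbacks**

Step 9 (double RCM). Risks are a slow eight-membered closure to a trisubstituted alkene, a slow acrylate closure next to the bulky silyloxy carbon, and cross-talk between the two diene pairs. The fallback sets out from 10 and comes back at 19; it makes the butenolide by furan oxidation so that only one metathesis ring closure remains. Commercial furan-3-carbaldehyde is allylated with (+)-Ipc2B(allyl) (Et2O, −78 °C) through (1R)-1-(furan-3-yl)but-3-en-1-yl diisopinocampheylborinate F1, and buffered H2O2 work-up gives (1R)-1-(furan-3-yl)but-3-en-1-ol F2. Photooxygenation with a hindered base (O2, hν, rose bengal, i-Pr2NEt, CH2Cl2, −78 °C) gives 5-hydroxy-4-[(1R)-1-hydroxybut-3-en-1-yl]furan-2(5H)-one F3, and NaBH4 (EtOH, 0 °C, then dilute acid) reduces it to 4-[(1R)-1-hydroxybut-3-en-1-yl]furan-2(5H)-one F4. Silylation with iPr2SiCl2/imidazole gives 4-[(1R)-1-{[chlorodi(propan-2-yl)silyl]oxy}but-3-en-1-yl]furan-2(5H)-one F5, which takes up 10 to give the silaketal 4-[(1R)-1-({[(5E)-6-methyl-2-methylidene-8-(2,6,6-trimethylcyclohex-1-en-1-yl)oct-5-en-1-yl]oxy}di(propan-2-yl)silyloxy)but-3-en-1-yl]furan-2(5H)-one F6. A single silicon-tethered RCM (second-generation Hoveyda–Grubbs catalyst, toluene, 80 °C, high dilution) then gives 19. The photooxygenation is done before 10 is attached because the electron-rich alkenes of 10 would react with singlet oxygen.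

Step 4 (carbomagnesiation of propargyl alcohol with a valuable homoallyl Grignard). Risks are low conversion, and Wurtz or protonation losses. The fallback sets out from 7 (through its Grignard reagent 8) and comes back at 10; it replaces carbometalation by an sp3–sp2 cross-coupling. Reagent 8 is coupled (Fe(acac)3 5 mol %, THF/NMP, 0 °C) with [(2-bromoprop-2-en-1-yl)oxy](tert-butyl)dimethylsilane F7, made from 2-bromoprop-2-en-1-ol with TBSCl and imidazole. This gives tert-butyl(dimethyl){[(5E)-6-methyl-2-methylidene-8-(2,6,6-trimethylcyclohex-1-en-1-yl)oct-5-en-1-yl]oxy}silane F8, and TBAF in THF then gives 10.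

Step 7 (allylboration of the labile acrylate-bearing enal 13). Risks are polymerisation or dimerisation of 13 and eroded ee. The fallback sets out from 11 and comes back at 15; it carries a silyl ether through oxidation and allylation and installs the acrylate last. Diol 11 is mono-silylated (NaH, TBSCl, THF) to 2-({[tert-butyl(dimethyl)silyl]oxy}methyl)prop-2-en-1-ol F9 and oxidised (MnO2, CH2Cl2) to 2-({[tert-butyl(dimethyl)silyl]oxy}methyl)prop-2-enal F10. Allylation with (+)-Ipc2B(allyl) proceeds through (3R)-1-{[tert-butyl(dimethyl)silyl]oxy}-2-methylidenehex-5-en-3-yl diisopinocampheylborinate F11 to (3R)-1-{[tert-butyl(dimethyl)silyl]oxy}-2-methylidenehex-5-en-3-ol F12. Desilylation (TBAF, AcOH, THF) gives (3R)-2-methylidenehex-5-ene-1,3-diol F13, and acylation at the primary hydroxyl (acryloyl chloride 1.0 equiv, 2,4,6-collidine, CH2Cl2, −78 °C) gives 15.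

**Further compounds**
F1 | step 9 | (1R)-1-(furan-3-yl)but-3-en-1-yl diisopinocampheylborinate | C=CC[C@@H](OB([C@H]1C[C@H]2C[C@@H]([C@@H]1C)C2(C)C)[C@H]1C[C@H]2C[C@@H]([C@@H]1C)C2(C)C)c1ccoc1
F2 | step 9 | (1R)-1-(furan-3-yl)but-3-en-1-ol | C=CC[C@@H](O)c1ccoc1
F3 | step 9 | 5-hydroxy-4-[(1R)-1-hydroxybut-3-en-1-yl]furan-2(5H)-one (epimers at C5) | C=CC[C@@H](O)C1=CC(=O)OC1O
F4 | step 9 | 4-[(1R)-1-hydroxybut-3-en-1-yl]furan-2(5H)-one | C=CC[C@@H](O)C1=CC(=O)OC1
F5 | step 9 | 4-[(1R)-1-{[chlorodi(propan-2-yl)silyl]oxy}but-3-en-1-yl]furan-2(5H)-one | C=CC[C@@H](O[Si](Cl)(C(C)C)C(C)C)C1=CC(=O)OC1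
F6 | step 9 | 4-[(1R)-1-({[(5E)-6-methyl-2-methylidene-8-(2,6,6-trimethylcyclohex-1-en-1-yl)oct-5-en-1-yl]oxy}di(propan-2-yl)silyloxy)but-3-en-1-yl]furan-2(5H)-one | C=CC[C@@H](O[Si](C(C)C)(C(C)C)OCC(=C)CC/C=C(\C)CCC2=C(C)CCCC2(C)C)C1=CC(=O)OC1
F7 | step 4 | [(2-bromoprop-2-en-1-yl)oxy](tert-butyl)dimethylsilane | CC(C)(C)[Si](C)(C)OCC(Br)=C
F8 | step 4 | tert-butyl(dimethyl){[(5E)-6-methyl-2-methylidene-8-(2,6,6-trimethylcyclohex-1-en-1-yl)oct-5-en-1-yl]oxy}silane | CC(C)(C)[Si](C)(C)OCC(=C)CC/C=C(\C)CCC1=C(C)CCCC1(C)C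
F9 | step 7 | 2-({[tert-butyl(dimethyl)silyl]oxy}methyl)prop-2-en-1-ol | CC(C)(C)[Si](C)(C)OCC(=C)CO
F10 | step 7 | 2-({[tert-butyl(dimethyl)silyl]oxy}methyl)prop-2-enal | CC(C)(C)[Si](C)(C)OCC(=C)C=O
F11 | step 7 | (3R)-1-{[tert-butyl(dimethyl)silyl]oxy}-2-methylidenehex-5-en-3-yl diisopinocampheylborinate | CC(C)(C)[Si](C)(C)OCC(=C)[C@@H](CC=C)OB([C@H]1C[C@H]2C[C@@H]([C@@H]1C)C2(C)C)[C@H]1C[C@H]2C[C@@H]([C@@H]1C)C2(C)C
F12 | step 7 | (3R)-1-{[tert-butyl(dimethyl)silyl]oxy}-2-methylidenehex-5-en-3-ol | CC(C)(C)[Si](C)(C)OCC(=C)[C@H](O)CC=C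
F13 | step 7 | (3R)-2-methylidenehex-5-ene-1,3-diol | OCC(=C)[C@H](O)CC=C
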